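**Plan**

1. Labdane numbering is used: ring A = C1–C5 and C10, ring B = C5–C10, C17 = formyl carbon on C8, side chain C11–C15 on C9. The last cuts are changes of oxidation level only (C17: CHO ⇐ CH2OH ⇐ CO2H ⇐ CO2tBu; C3: OH ⇐ C=O).
2. Ring B is cut at C5–C6 and C8–C9. It holds a crotonate-like unit C6H2–C7H=C8(–C17) between C5, the β-carbon of a ring A enone (C3=O, C4=C5), and C9, an alkene carbon of the side chain. C6 (γ-carbon) is joined to C5 as a vinylogous nucleophile and C8 (α-carbon) to C9 as a vinyl radical, a formal [3+3] annulation.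
3. The C3–C4 enolate left by the first bond formation takes the second methyl on C4. The bromine on C8, the silyl enol ether and the tert-butyl ester are helpers that are removed on the way.
4. The C9=C11 alkene is cut next (Wittig). This leaves a ring A enone aldehyde (C9 = CHO), which comes from methacrolein by a Diels–Alder reaction.
5. Forward order: ring A (Diels–Alder), side chain joined (Wittig), ring B closed onto ring A (annulation), redox end game.
6. Stereochemistry: C10 from the catalytic asymmetric Diels–Alder reaction, C13 from (R)-3-methylglutaric acid monomethyl ester, C5 and C9 in the annulation under control of C10, C3 by axial hydride delivery.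

Key step: step 8

Remark: (1E)-1-methoxy-2-methyl-3-(trimethylsilyloxy)buta-1,3-diene, (R)-3-methylglutaric acid monomethyl ester and tert-butyl crotonate are taken to be commercial.

**Step 1**
Reactants: 1 methacrolein; 2 (1E)-1-methoxy-2-methyl-3-(trimethylsilyloxy)buta-1,3-diene
Product: 4 (1R)-1,3-dimethyl-4-oxocyclohex-2-ene-1-carbaldehyde, via silyl enol ether cycloadduct 3 (not isolated)
Conditions: B-(o-tolyl)oxazaborolidine from (R)-α,α-diphenylprolinol, protonated by Tf2NH (10 mol%; the catalyst enantiomer that gives the 1R aldehyde is used), CH2Cl2, −78 °C; then 1 M HCl, THF, 0 °C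
Reagents that add atoms: none
Why: The chiral Lewis acid should catalyse a Diels–Alder reaction in which the formyl-bearing carbon bonds to the methoxy-bearing diene terminus (ortho rule) and one face of the coordinated enal is shielded, which sets the quaternary C10, and acid then unmasks the enone by hydrolysis of the silyl enol ether and loss of methanol.

**Step 2**
Reactants: 5 (3R)-5-methoxy-3-methyl-5-oxopentanoic acid
Product: 6 methyl (3R)-5-hydroxy-3-methylpentanoate
Conditions: BH3·SMe2, THF, 0 °C to rt; MeOH quench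
Reagents that add atoms: none
Why: Borane reduces the free carboxylic acid through an acyloxyborane much faster than the methyl ester (chemoselective borane reduction) and does not touch the C13 stereocentre.

**Step 3**
Reactants: 6 methyl (3R)-5-hydroxy-3-methylpentanoate
Product: 7 methyl (3S)-5-iodo-3-methylpentanoate
Conditions: I2, PPh3, imidazole, CH2Cl2, 0 °C to rt
Reagents that add atoms: iodine, II
Why: Appel-type iodination should replace the primary hydroxyl by iodide through SN2 attack on the alkoxyphosphonium ion, leaving ester and stereocentre untouched (the descriptor changes only because the priorities change).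

**Step 4**
Reactants: 7 methyl (3S)-5-iodo-3-methylpentanoate
Product: 8 [(3S)-5-methoxy-3-methyl-5-oxopentyl]triphenylphosphonium iodide
Conditions: PPh3, MeCN, reflux
Reagents that add atoms: triphenylphosphine, c1ccc(cc1)P(c1ccccc1)c1ccccc1
Why: SN2 alkylation of triphenylphosphine by the primary iodide should give the Wittig salt.

**Step 5**
Reactants: 8 [(3S)-5-methoxy-3-methyl-5-oxopentyl]triphenylphosphonium iodide; 4 (1R)-1,3-dimethyl-4-oxocyclohex-2-ene-1-carbaldehyde
Product: 10 methyl (3R,5Z)-6-[(1S)-1,3-dimethyl-4-oxocyclohex-2-en-1-yl]-3-methylhex-5-enoate, via phosphorus ylide 9 (not isolated)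
Conditions: NaN(SiMe3)2, THF, −78 °C; then 4, −78 °C to 0 °C
Reagents that add atoms: none
Why: Wittig olefination with the salt-free, non-stabilised ylide at low temperature should give the (Z)-alkene and should react only at the non-enolisable formyl group, not at the hindered conjugated ketone.

**Step 6**
Reactants: 11 tert-butyl (2E)-but-2-enoate
Product: 13 tert-butyl (2Z)-2-bromobut-2-enoate, via dibromide 12 (not isolated)
Conditions: Br2, CH2Cl2, 0 °C; then Et3N, 0 °C to rt
Reagents that add atoms: bromine, BrBr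
Why: Anti addition of bromine to the enoate followed by base-induced loss of HBr through the acidic α-hydrogen should give the more stable (Z)-2-bromo enoate (bromination–dehydrobromination).

**Step 7**
Reactants: 13 tert-butyl (2Z)-2-bromobut-2-enoate
Product: 14 {[(1Z)-2-bromo-1-tert-butoxybuta-1,3-dien-1-yl]oxy}(tert-butyl)dimethylsilane
Conditions: LiN(iPr)2, TBSCl, THF/DMPU, −78 °C
Reagents that add atoms: tert-butyl(chloro)dimethylsilane, CC(C)(C)[Si](C)(C)Cl
Why: γ-Deprotonation of the enoate and O-silylation of the extended enolate should give the vinylketene silyl acetal (silyl dienolate formation); the ketene acetal geometry is of no consequence.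

**Step 8**
Reactants: 10 methyl (3R,5Z)-6-[(1S)-1,3-dimethyl-4-oxocyclohex-2-en-1-yl]-3-methylhex-5-enoate; 14 {[(1Z)-2-bromo-1-tert-butoxybuta-1,3-dien-1-yl]oxy}(tert-butyl)dimethylsilane
Product: 17 tert-butyl (1S,4aS,8aR)-1-[(3R)-5-methoxy-3-methyl-5-oxopentyl]-5,5,8a-trimethyl-6-oxo-1,4,4a,5,6,7,8,8a-octahydronaphthalene-2-carboxylate, via silyl enol ether 15 (not isolated), via bromo enoate ketone 16 (not isolated)
Conditions: one pot: (i) Tf2NH (5 mol%, gives TBSNTf2 in situ), CH2Cl2, −78 °C; (ii) TASF [(Me2N)3S+ Me3SiF2−], MeI, THF, −78 to 0 °C, then volatiles removed; (iii) Bu3SnH (slow addition), AIBN, PhH, 80 °C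
Reagents that add atoms: iodomethane, CI
Why: The silyl Lewis acid activates the enone of 10 so that dienolate 14 attacks C5 through its unsubstituted γ-carbon and the silyl group passes to the C3 oxygen (15); fluoride then frees the regiodefined C3–C4 enolate, which MeI methylates at C4 (16), and Bu3Sn• abstracts bromine from C8 to give a vinyl radical that closes ring B by 6-exo-trig attack on C9 before the C11 radical takes hydrogen from Bu3SnH. The closest known reaction types are the vinylogous Mukaiyama–Michael addition, the fluoride-mediated alkylation of silyl enol ethers and the cyclisation of vinyl radicals onto alkenes. C5 is set in the intermolecular stage: the nucleophile should enter the enone face opposite the larger (Z)-alkenyl group on the quaternary C10, hence cis to the C10 methyl, which is what the trans ring fusion needs. C9 is set in the radical closure through a chair-like transition state with the attacked alkene pseudo-equatorial, so that C11 ends equatorial and cis to the C10 methyl. The step needs γ- over α-attack of the dienolate (secured by the α-bromine, the bulky ester and the silyl Lewis acid), methylation before the radical stage (a C3–C4 enol ether would capture the vinyl radical in a 5-exo mode) and cyclisation faster than reduction (low stationary Bu3SnH concentration).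

**Step 9**
Reactants: 17 tert-butyl (1S,4aS,8aR)-1-[(3R)-5-methoxy-3-methyl-5-oxopentyl]-5,5,8a-trimethyl-6-oxo-1,4,4a,5,6,7,8,8a-octahydronaphthalene-2-carboxylate
Product: 18 (1S,4aS,8aR)-1-[(3R)-5-methoxy-3-methyl-5-oxopentyl]-5,5,8a-trimethyl-6-oxo-1,4,4a,5,6,7,8,8a-octahydronaphthalene-2-carboxylic acid
Conditions: CF3CO2H, CH2Cl2, 0 °C to rt
Reagents that add atoms: none
Why: Acidolysis of the tert-butyl ester with loss of isobutene should free the conjugated acid while the methyl ester survives, which tells C17 apart from C15.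

**Step 10**
Reactants: 18 (1S,4aS,8aR)-1-[(3R)-5-methoxy-3-methyl-5-oxopentyl]-5,5,8a-trimethyl-6-oxo-1,4,4a,5,6,7,8,8a-octahydronaphthalene-2-carboxylic acid
Product: 19 (1S,4aS,6R,8aR)-6-hydroxy-1-[(3R)-5-methoxy-3-methyl-5-oxopentyl]-5,5,8a-trimethyl-1,4,4a,5,6,7,8,8a-octahydronaphthalene-2-carboxylic acid
Conditions: NaBH4, MeOH, 0 °C
Reagents that add atoms: none
Why: NaBH4 reduces only the ketone, and axial hydride delivery on the face opposite the axial methyl groups on C4 and C10 should give the equatorial C3 alcohol, cis to the C10 methyl.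

**Step 11**
Reactants: 19 (1S,4aS,6R,8aR)-6-hydroxy-1-[(3R)-5-methoxy-3-methyl-5-oxopentyl]-5,5,8a-trimethyl-1,4,4a,5,6,7,8,8a-octahydronaphthalene-2-carboxylic acid
Product: 20 methyl (3R)-5-[(1S,4aS,6R,8aS)-6-hydroxy-2-(hydroxymethyl)-5,5,8a-trimethyl-1,4,4a,5,6,7,8,8a-octahydronaphthalen-1-yl]-3-methylpentanoate
Conditions: BH3·SMe2, THF, 0 °C to rt; MeOH quench
Reagents that add atoms: none
Why: Borane should reduce the carboxylic acid to the allylic alcohol in the presence of the methyl ester (chemoselective borane reduction), and the trisubstituted, electron-poor C7=C8 bond should resist hydroboration.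

**Step 12**
Reactants: 20 methyl (3R)-5-[(1S,4aS,6R,8aS)-6-hydroxy-2-(hydroxymethyl)-5,5,8a-trimethyl-1,4,4a,5,6,7,8,8a-octahydronaphthalen-1-yl]-3-methylpentanoate
Product: 21 methyl (3R)-5-[(1S,4aS,6R,8aR)-2-formyl-6-hydroxy-5,5,8a-trimethyl-1,4,4a,5,6,7,8,8a-octahydronaphthalen-1-yl]-3-methylpentanoate
Conditions: MnO2, CH2Cl2, rt
Reagents that add atoms: none
Why: MnO2 should oxidise only the allylic primary alcohol to the enal and leave the saturated secondary C3 alcohol untouched (chemoselective allylic oxidation).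

**Compound list**

1 | methacrolein | CC(=C)C=O | starting material
2 | (1E)-1-methoxy-2-methyl-3-(trimethylsilyloxy)buta-1,3-diene | CO/C=C(C)/C(=C)O[Si](C)(C)C | starting material
3 | (1R)-2-methoxy-1,3-dimethyl-4-(trimethylsilyloxy)cyclohex-3-ene-1-carbaldehyde (both C2 epimers, C2 left open) | O=C[C@@]1(C)C(OC)C(C)=C(O[Si](C)(C)C)CC1 | intermediate
4 | (1R)-1,3-dimethyl-4-oxocyclohex-2-ene-1-carbaldehyde | O=C[C@@]1(C)C=C(C)C(=O)CC1 | intermediate
5 | (3R)-5-methoxy-3-methyl-5-oxopentanoic acid | COC(=O)C[C@H](C)CC(=O)O | starting material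
6 | methyl (3R)-5-hydroxy-3-methylpentanoate | COC(=O)C[C@H](C)CCO | intermediate
7 | methyl (3S)-5-iodo-3-methylpentanoate | COC(=O)C[C@H](C)CCI | intermediate
8 | [(3S)-5-methoxy-3-methyl-5-oxopentyl]triphenylphosphonium iodide | COC(=O)C[C@H](C)CC[P+](c1ccccc1)(c1ccccc1)c1ccccc1.[I-] | intermediate
9 | methyl (3S)-3-methyl-5-(triphenyl-λ5-phosphanylidene)pentanoate | COC(=O)C[C@H](C)CC=P(c1ccccc1)(c1ccccc1)c1ccccc1 | intermediate
10 | methyl (3R,5Z)-6-[(1S)-1,3-dimethyl-4-oxocyclohex-2-en-1-yl]-3-methylhex-5-enoate | COC(=O)C[C@H](C)C/C=C\[C@@]1(C)C=C(C)C(=O)CC1 | intermediate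
11 | tert-butyl (2E)-but-2-enoate | C/C=C/C(=O)OC(C)(C)C | starting material
12 | tert-butyl (2RS,3SR)-2,3-dibromobutanoate (racemic, one enantiomer drawn) | C[C@H](Br)[C@H](Br)C(=O)OC(C)(C)C | intermediate
13 | tert-butyl (2Z)-2-bromobut-2-enoate | C/C=C(\Br)C(=O)OC(C)(C)C | intermediate
14 | {[(1Z)-2-bromo-1-tert-butoxybuta-1,3-dien-1-yl]oxy}(tert-butyl)dimethylsilane | C=C/C(Br)=C(/O[Si](C)(C)C(C)(C)C)OC(C)(C)C | intermediate
15 | methyl (3R,5Z)-6-[(1S,2S)-2-[(2Z)-3-bromo-4-tert-butoxy-4-oxobut-2-en-1-yl]-4-{[tert-butyl(dimethyl)silyl]oxy}-1,3-dimethylcyclohex-3-en-1-yl]-3-methylhex-5-enoate | COC(=O)C[C@H](C)C/C=C\[C@]1(C)CCC(O[Si](C)(C)C(C)(C)C)=C(C)[C@H]1C/C=C(\Br)C(=O)OC(C)(C)C | intermediate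
16 | methyl (3R,5Z)-6-[(1S,2S)-2-[(2Z)-3-bromo-4-tert-butoxy-4-oxobut-2-en-1-yl]-1,3,3-trimethyl-4-oxocyclohexyl]-3-methylhex-5-enoate | COC(=O)C[C@H](C)C/C=C\[C@]1(C)CCC(=O)C(C)(C)[C@H]1C/C=C(\Br)C(=O)OC(C)(C)C | intermediate
17 | tert-butyl (1S,4aS,8aR)-1-[(3R)-5-methoxy-3-methyl-5-oxopentyl]-5,5,8a-trimethyl-6-oxo-1,4,4a,5,6,7,8,8a-octahydronaphthalene-2-carboxylate | COC(=O)C[C@H](C)CC[C@@H]1C(C(=O)OC(C)(C)C)=CC[C@@H]2C(C)(C)C(=O)CC[C@@]12C | intermediate
18 | (1S,4aS,8aR)-1-[(3R)-5-methoxy-3-methyl-5-oxopentyl]-5,5,8a-trimethyl-6-oxo-1,4,4a,5,6,7,8,8a-octahydronaphthalene-2-carboxylic acid | COC(=O)C[C@H](C)CC[C@@H]1C(C(=O)O)=CC[C@@H]2C(C)(C)C(=O)CC[C@@]12C | intermediate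
19 | (1S,4aS,6R,8aR)-6-hydroxy-1-[(3R)-5-methoxy-3-methyl-5-oxopentyl]-5,5,8a-trimethyl-1,4,4a,5,6,7,8,8a-octahydronaphthalene-2-carboxylic acid | COC(=O)C[C@H](C)CC[C@@H]1C(C(=O)O)=CC[C@@H]2C(C)(C)[C@H](O)CC[C@@]12C | intermediate
20 | methyl (3R)-5-[(1S,4aS,6R,8aS)-6-hydroxy-2-(hydroxymethyl)-5,5,8a-trimethyl-1,4,4a,5,6,7,8,8a-octahydronaphthalen-1-yl]-3-methylpentanoate | COC(=O)C[C@H](C)CC[C@@H]1C(CO)=CC[C@@H]2C(C)(C)[C@H](O)CC[C@@]12C | intermediate
21 | methyl (3R)-5-[(1S,4aS,6R,8aR)-2-formyl-6-hydroxy-5,5,8a-trimethyl-1,4,4a,5,6,7,8,8a-octahydronaphthalen-1-yl]-3-methylpentanoate | COC(=O)C[C@H](C)CC[C@@H]1C(C=O)=CC[C@@H]2C(C)(C)[C@H](O)CC[C@@]12C | target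

**Step count and risks**

Total step count: 12. Longest linear sequence: 9 steps (5 → 6 → 7 → 8 → 10 → 17 → 18 → 19 → 20 → 21, that is steps 2, 3, 4, 5, 8, 9, 10, 11 and 12).

Steps most likely to fail:

Step 8. The intermolecular Michael addition may show poor facial selectivity at C5, because the (Z)-alkenyl group and the methyl group on C10 differ only moderately in size. The vinyl radical may also be reduced, or close in the 7-endo mode, before the 6-exo closure. The fallback sets out from 4 and comes back at 16. The formyl group of 4 is first turned into a much bulkier sp3 substituent by acetalisation with 2,2-dimethylpropane-1,3-diol (PPTS, benzene, reflux), which should give (4R)-4-(5,5-dimethyl-1,3-dioxan-2-yl)-2,4-dimethylcyclohex-2-en-1-one F1. Fluoride-triggered Michael addition of 14 (TASF, THF, −78 °C), now steered to the face opposite the dioxanyl group, and methylation of the resulting enolate with MeI should give tert-butyl (2Z)-2-bromo-4-[(1S,6R)-6-(5,5-dimethyl-1,3-dioxan-2-yl)-2,2,6-trimethyl-3-oxocyclohexyl]but-2-enoate F2. Mild hydrolysis (PPTS, aqueous acetone) should free tert-butyl (2Z)-2-bromo-4-[(1S,6R)-6-formyl-2,2,6-trimethyl-3-oxocyclohexyl]but-2-enoate F3. Wittig reaction of F3 with ylide 9 should then give 16, which is cyclised with Bu3SnH and AIBN as in the last stage of step 8.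

Step 7. γ-Deprotonation of the bromo enoate may be overrun by attack of the amide base on bromine or by loss of bromide from the extended enolate. The fallback sets out from 11 and comes back at 14. The lithium dienolate of 11 (LiN(iPr)2, THF, −78 °C) is brominated at its α-carbon with 1,2-dibromotetrachloroethane, which should give the deconjugated ester tert-butyl (2RS)-2-bromobut-3-enoate F4. Its acidic α-hydrogen then allows soft enolisation (TBSOTf, Et3N, CH2Cl2, 0 °C) to 14 without a strong base.

Step 1. The Lewis-acid-catalysed cycloaddition may be diverted to hetero-Diels–Alder addition at the formyl group, or the enantiomeric purity of the quaternary centre may be insufficient. The fallback sets out from commercial methyl 2-formylpropanoate and pent-1-en-3-one (not from a numbered compound) and comes back at 4. Enantioselective Michael addition under catalysis by a cinchona-alkaloid base should give methyl (2R)-2-formyl-2-methyl-5-oxoheptanoate F5. Pyrrolidinium acetate should effect the intramolecular aldol condensation to methyl (1R)-1,3-dimethyl-4-oxocyclohex-2-ene-1-carboxylate F6. LiAlH4 (THF, 0 °C) should reduce ketone and ester to (4R)-4-(hydroxymethyl)-2,4-dimethylcyclohex-2-en-1-ol F7 (both carbinol epimers). Oxidation of both hydroxyl groups with Dess–Martin periodinane should return 4.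

**Further compounds**

F1 | step 8 | (4R)-4-(5,5-dimethyl-1,3-dioxan-2-yl)-2,4-dimethylcyclohex-2-en-1-one | CC1(C)COC(OC1)[C@@]1(C)C=C(C)C(=O)CC1
F2 | step 8 | tert-butyl (2Z)-2-bromo-4-[(1S,6R)-6-(5,5-dimethyl-1,3-dioxan-2-yl)-2,2,6-trimethyl-3-oxocyclohexyl]but-2-enoate | CC1(C)COC(OC1)[C@]1(C)CCC(=O)C(C)(C)[C@H]1C/C=C(\Br)C(=O)OC(C)(C)C
F3 | step 8 | tert-butyl (2Z)-2-bromo-4-[(1S,6R)-6-formyl-2,2,6-trimethyl-3-oxocyclohexyl]but-2-enoate | O=C[C@]1(C)CCC(=O)C(C)(C)[C@H]1C/C=C(\Br)C(=O)OC(C)(C)C
F4 | step 7 | tert-butyl (2RS)-2-bromobut-3-enoate (racemic) | C=CC(Br)C(=O)OC(C)(C)C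
F5 | step 1 | methyl (2R)-2-formyl-2-methyl-5-oxoheptanoate | CCC(=O)CC[C@](C)(C=O)C(=O)OC
F6 | step 1 | methyl (1R)-1,3-dimethyl-4-oxocyclohex-2-ene-1-carboxylate | COC(=O)[C@@]1(C)C=C(C)C(=O)CC1
F7 | step 1 | (4R)-4-(hydroxymethyl)-2,4-dimethylcyclohex-2-en-1-ol (both C1 epimers, C1 left open) | OC[C@@]1(C)C=C(C)C(O)CC1
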